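I wanted to know which way of running the same charges leaves the most target after 2.5 min, so I reckoned what stays missing instead of what gets made.

| setting | green | blue | gamma | beta | zeta | eta |
|---|---|---|---|---|---|---|
| starting material | 49 mM | 49 mM | 49 mM (fed, over 1.25 min) | 49 mM | 49 mM | 49 mM |
| second substrate | 1 equiv | 0.50 equiv | 1.00 equiv | 1.00 equiv (fed, over 1.25 min) | 1.00 equiv | 1.00 equiv |
| free enzyme | 0.05 mol% | 0.05 mol% | 0.05 mol% | 0.05 mol% | 0.05 mol% | 0.05 mol% |
| remark | run made earlier | run made earlier | a stirred flask in which starting material is dosed at a steady rate over 1.25 min without added volume, worked up at 2.5 min | a stirred flask in which second substrate is dosed at a steady rate over 1.25 min without added volume, worked up at 2.5 min | a single well-mixed tank run continuously and read at steady state, 2.5 min in it on average | a closed flask charged with all of it at once and left for 2.5 min |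
| time |  |  | 2.5 min | 2.5 min |  | 2.5 min |

- the set-up with the highest amount of target at the outlet or at the end, in percent of the starting material put in ("none" if the first two lie within 2 percentage points) (gamma / beta / zeta / eta / none)
- amount of target at the outlet or at the end, in percent of the starting material put in, gamma
- amount of target at the outlet or at the end, in percent of the starting material put in, beta
- amount of target at the outlet or at the end, in percent of the starting material put in, zeta
- amount of target at the outlet or at the end, in percent of the starting material put in, eta

- the stated concentrations are those of everything mixed, before any reaction; amounts are the same in each set-up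
- the feed brings no volume worth counting
- the earlier runs were made in a closed, stirred flask

| run | time / s | target / % |
|---|---|---|
| green | 12.0 | 18.6 |
| green | 25.0 | 34.9 |
| green | 40.0 | 50.3 |
| green | 50.0 | 59.4 |
| green | 60.0 | 67.2 |
| green | 80.0 | 79.2 |
| green | 90.0 | 83.5 |
| blue | 10.0 | 10.2 |
| blue | 12.0 | 12.2 |
| blue | 20.0 | 18.4 |
| blue | 30.0 | 24.8 |

(standard deviation of a reading: 0.5 percentage points)

I read the green table from the bottom. From 60.0 s to 90.0 s the remainder, the part of the charge not yet target, fell from 32.8% to 16.5%, which makes 0.0229 s⁻¹ the tail constant, the fall per second of the logarithm of the remainder. The top row differs: its first reading gives 0.0171 s⁻¹, smaller, so one constant did not hold from the start.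

The blue table surprised me. Its last reading, taken as c(second substrate) against that run's own charge, gives 0.0228 s⁻¹, about the same, although at that reading 75.2% of blue's starting material was not yet target, against 32.8% at the start of the green stretch. So I treated the tail as pseudo-first-order in second substrate.

Eta has green's charges, so I started from green's last reading and reckoned the correction: for 60.0 s more, my estimate was 4.18% missing. For zeta I took the remainder as one over one plus the constant times the mean stay, 22.5%, which lies inside the span I had read. A fed flask has 75.0 s after its feed, so to match eta it needed 23.3% missing at feed's end. Green, with everything in from the start, was first below that at its reading at 80.0 s, later than the end of the feed at 1.25 min, so I put both fed flasks behind eta.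

The forecast said 96.2% for eta, 93.9% for gamma, 91.5% for beta and 77.3% for zeta: “Eta wins narrowly”. My estimate for eta, 95.8%, was lower than its figure.

The simulation put eta first: eta 96.2%, gamma 92.9%, beta 91.1%, zeta 77.2%.

    starting material + free enzyme ⇌ first complex (K = 99.0 M⁻¹, k = 11000 M⁻¹ s⁻¹)
    second complex → free enzyme + target (k = 180 s⁻¹)
    first complex → loaded enzyme + first product (k = 130 s⁻¹)
    free enzyme ⇌ dormant form (K = 0.400, k = 0.0490 s⁻¹)
    second substrate + loaded enzyme ⇌ second complex (K = 8.10 M⁻¹, k = 59000 M⁻¹ s⁻¹)

A neighbour of eta was charged with 0.400 equiv of second substrate, which made that substrate the limiting reagent. I applied the tail constant to it: after 2.5 min the reckoning leaves 3.22% of its own charge, so target falls just short of that charge. The neighbour held less than that, with 0.916% of its charge of second substrate still there at 2.50 min, beside 60.3% of starting material and 39.6% of target, both in percent of the starting material charged.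

(The data were computed with constants of no real substance; the scatter is artificial.)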